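**Retrosynthetic overview**
- Target ⇒ its tris(benzyl ether) acid (global hydrogenolysis) ⇒ the depside aldehyde (Pinnick oxidation), so the ring-B carboxyl needs no protecting group.
- Depside aldehyde ⇒ acyl–O disconnection into a ring-A acid (4-OBn, 2-OMe) and a ring-B phenol aldehyde (2,4-di-OBn, free 3-OH).
- Both halves ⇐ one common intermediate, 1,3-bis(benzyloxy)-5-propylbenzene. Ring A: Vilsmeier formylation, chelation-controlled ortho-debenzylation, O-methylation, Pinnick. Ring B: C-2 lithiation–borylation–oxidation, then Vilsmeier formylation.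
- Key C–C disconnection: the aryl–CH2 bond of the common intermediate ⇒ aryl bromide + propanal, whose carbonyl carbon serves as an n-propyl carbanion (N–H hydrazone, Ni catalysis, loss of N2).
- Ring formation: none; both benzene rings are carried in from the one aryl bromide.

Assumption: the target has no stereocentre or stereogenic double bond, so nothing has to be set for "the single enantiomer"; 1,3-bis(benzyloxy)-5-bromobenzene is taken as a catalogue aryl bromide.

**Step 1**
Reactants: 1 1,3-bis(benzyloxy)-5-bromobenzene; 2 propanal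
Product: 4 1,3-bis(benzyloxy)-5-propylbenzene, via propanal hydrazone 3 (not isolated)
Conditions: 2 (3 eq), N2H4·H2O (3.3 eq), THF, 0 °C→rt, 1 h, 4 Å MS; then 1, Ni(cod)2 (10 mol %), PMe3 (20 mol %), DBU (2 eq), THF, 60 °C, 24 h
Reagents that add atoms: hydrazine hydrate, NN.O (its two N atoms sit only in intermediate 3 and leave as N2; nothing from it stays in 4)
Why: Proposed new method: DBU deprotonates the N–H hydrazone 3 to an aza-allyl anion (HN=N–CH(–)Et ↔ –HN–N=CHEt) whose former carbonyl carbon is nucleophilic, so after oxidative addition of the Ar–Br bond of 1 to Ni(0) it binds nickel through carbon, the Ar–Ni–CH(Et)N=NH species loses N2 in a Wolff–Kishner-type step, and reductive elimination/protonation gives the Ar–CH2CH2CH3 bond between an aryl-halide carbon and an aldehyde carbon that are both electrophiles by nature; the closest known reaction type is the nickel-catalysed denitrogenative cross-coupling of N-unsubstituted aldehyde hydrazones (established mainly for aromatic aldehydes) with aryl halides and phenol sulfonates, extended here to an enolisable aliphatic aldehyde; no stereocentre is formed.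

**Step 2**
Reactants: 4 1,3-bis(benzyloxy)-5-propylbenzene
Product: 5 2,4-bis(benzyloxy)-6-propylbenzaldehyde
Conditions: POCl3 (1.5 eq), DMF, 0 °C→80 °C; then H2O
Reagents that add atoms: N,N-dimethylformamide, CN(C)C=O (formyl carbon); water, O (formyl oxygen)
Why: Vilsmeier–Haack formylation of a 5-alkylresorcinol diether goes para to one ether oxygen and ortho to the other (C-4) and not to the doubly flanked C-2, as in the dimethyl ether series; no stereocentre is formed.

**Step 3**
Reactants: 5 2,4-bis(benzyloxy)-6-propylbenzaldehyde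
Product: 6 4-(benzyloxy)-2-hydroxy-6-propylbenzaldehyde
Conditions: MgBr2·OEt2 (3 eq), toluene/Et2O, 80 °C; then H2O
Reagents that add atoms: none
Why: Chelation-controlled Lewis-acid debenzylation: Mg(II) bridges the aldehyde oxygen and the ortho benzyloxy oxygen, and bromide removes only that benzyl group, so the 4-benzyl ether stays.

**Step 4**
Reactants: 6 4-(benzyloxy)-2-hydroxy-6-propylbenzaldehyde
Product: 7 4-(benzyloxy)-2-methoxy-6-propylbenzaldehyde
Conditions: MeI (1.5 eq), K2CO3 (2 eq), DMF, rt→40 °C
Reagents that add atoms: iodomethane, CI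
Why: Williamson O-methylation of the only free (salicyl-type) phenol; the aldehyde has no α-hydrogen and is inert to carbonate.

**Step 5**
Reactants: 7 4-(benzyloxy)-2-methoxy-6-propylbenzaldehyde
Product: 8 4-(benzyloxy)-2-methoxy-6-propylbenzoic acid
Conditions: NaClO2, NaH2PO4, 2-methyl-2-butene, t-BuOH/THF/H2O, 0 °C→rt
Reagents that add atoms: sodium chlorite, [Na+].[O-]Cl=O
Why: Pinnick oxidation converts the hindered, electron-rich aldehyde to the acid without touching the ethers, and the alkene scavenges HOCl so the ring is not chlorinated.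

**Step 6**
Reactants: 4 1,3-bis(benzyloxy)-5-propylbenzene
Product: 11 2,6-bis(benzyloxy)-4-propylphenol, via aryllithium 9 (not isolated), via dimethyl arylboronate 10 (not isolated)
Conditions: n-BuLi (1.2 eq), THF, 0 °C→rt, 2 h; B(OMe)3, −78 °C→rt; then AcOH, 30 % H2O2, 0 °C→rt
Reagents that add atoms: n-butyllithium, [Li]CCCC (lithium in 9 only); trimethyl borate, COB(OC)OC (boron and two methoxy groups in 10 only); hydrogen peroxide, OO (the phenolic oxygen of 11)
Why: Directed ortho-metalation at the C–H flanked by both ether oxygens (no TMEDA, to keep benzylic OCH2 metalation down), borylation and oxidative 1,2-aryl shift from boron to oxygen give the phenol that is the differentiated central oxygen of ring B.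

**Step 7**
Reactants: 11 2,6-bis(benzyloxy)-4-propylphenol
Product: 12 2,4-bis(benzyloxy)-3-hydroxy-6-propylbenzaldehyde
Conditions: POCl3 (3 eq), DMF, 0 °C→70 °C; then H2O, 50 °C
Reagents that add atoms: N,N-dimethylformamide, CN(C)C=O (formyl carbon); water, O (formyl oxygen)
Why: Vilsmeier–Haack formylation at the only open ring position type (ortho to one benzyloxy, para to the other, as in 3,4,5-trialkoxytoluenes); any O-formimidate formed on the phenol reverts to the phenol on hydrolysis.

**Step 8**
Reactants: 8 4-(benzyloxy)-2-methoxy-6-propylbenzoic acid; 12 2,4-bis(benzyloxy)-3-hydroxy-6-propylbenzaldehyde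
Product: 14 2,6-bis(benzyloxy)-3-formyl-4-propylphenyl 4-(benzyloxy)-2-methoxy-6-propylbenzoate, via acid chloride 13 (not isolated)
Conditions: (COCl)2, cat. DMF, CH2Cl2, 0 °C→rt, evaporate; then 12, Et3N (3 eq), DMAP (0.3 eq), CH2Cl2, rt→40 °C
Reagents that add atoms: oxalyl chloride, O=C(Cl)C(=O)Cl (chlorine in 13 only)
Why: Acid chloride formation followed by DMAP-catalysed acyl transfer to the single free phenol puts the ester on the central oxygen of ring B; the non-enolisable aldehyde and the benzyl ethers are inert.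

**Step 9**
Reactants: 14 2,6-bis(benzyloxy)-3-formyl-4-propylphenyl 4-(benzyloxy)-2-methoxy-6-propylbenzoate
Product: 15 2,4-bis(benzyloxy)-3-{[4-(benzyloxy)-2-methoxy-6-propylbenzoyl]oxy}-6-propylbenzoic acid
Conditions: NaClO2, NaH2PO4, 2-methyl-2-butene, t-BuOH/THF/H2O, 0 °C→rt
Reagents that add atoms: sodium chlorite, [Na+].[O-]Cl=O
Why: Pinnick oxidation under buffered, mildly acidic conditions oxidises the aldehyde to the ring-B carboxylic acid and leaves the aryl ester intact.

**Step 10**
Reactants: 15 2,4-bis(benzyloxy)-3-{[4-(benzyloxy)-2-methoxy-6-propylbenzoyl]oxy}-6-propylbenzoic acid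
Product: 16 2,4-dihydroxy-3-[(4-hydroxy-2-methoxy-6-propylbenzoyl)oxy]-6-propylbenzoic acid
Conditions: H2 (1 atm), 10 % Pd/C, EtOAc, rt
Reagents that add atoms: none
Why: Catalytic hydrogenolysis removes all three benzyl ethers under neutral conditions, so the aryl ester, the methyl ether and the acid survive and no acyl migration or decarboxylation is provoked.

**Compound list**
1 | 1,3-bis(benzyloxy)-5-bromobenzene | Brc1cc(OCc2ccccc2)cc(OCc2ccccc2)c1 | starting material
2 | propanal | CCC=O | starting material
3 | propanal hydrazone ((E)-propylidenehydrazine) | CC/C=N/N | intermediate (not isolated)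
4 | 1,3-bis(benzyloxy)-5-propylbenzene | CCCc1cc(OCc2ccccc2)cc(OCc2ccccc2)c1 | intermediate
5 | 2,4-bis(benzyloxy)-6-propylbenzaldehyde | CCCc1cc(OCc2ccccc2)cc(OCc2ccccc2)c1C=O | intermediate
6 | 4-(benzyloxy)-2-hydroxy-6-propylbenzaldehyde | CCCc1cc(OCc2ccccc2)cc(O)c1C=O | intermediate
7 | 4-(benzyloxy)-2-methoxy-6-propylbenzaldehyde | CCCc1cc(OCc2ccccc2)cc(OC)c1C=O | intermediate
8 | 4-(benzyloxy)-2-methoxy-6-propylbenzoic acid | CCCc1cc(OCc2ccccc2)cc(OC)c1C(=O)O | intermediate
9 | [2,6-bis(benzyloxy)-4-propylphenyl]lithium (aryllithium) | [Li]c1c(OCc2ccccc2)cc(CCC)cc1OCc1ccccc1 | intermediate (not isolated)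
10 | dimethyl [2,6-bis(benzyloxy)-4-propylphenyl]boronate (dimethyl arylboronate) | COB(OC)c1c(OCc2ccccc2)cc(CCC)cc1OCc1ccccc1 | intermediate (not isolated)
11 | 2,6-bis(benzyloxy)-4-propylphenol | Oc1c(OCc2ccccc2)cc(CCC)cc1OCc1ccccc1 | intermediate
12 | 2,4-bis(benzyloxy)-3-hydroxy-6-propylbenzaldehyde | CCCc1cc(OCc2ccccc2)c(O)c(OCc2ccccc2)c1C=O | intermediate
13 | 4-(benzyloxy)-2-methoxy-6-propylbenzoyl chloride (acid chloride) | CCCc1cc(OCc2ccccc2)cc(OC)c1C(=O)Cl | intermediate (not isolated)
14 | 2,6-bis(benzyloxy)-3-formyl-4-propylphenyl 4-(benzyloxy)-2-methoxy-6-propylbenzoate | CCCc1cc(OCc2ccccc2)cc(OC)c1C(=O)Oc1c(OCc2ccccc2)cc(CCC)c(C=O)c1OCc1ccccc1 | intermediate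
15 | 2,4-bis(benzyloxy)-3-{[4-(benzyloxy)-2-methoxy-6-propylbenzoyl]oxy}-6-propylbenzoic acid | CCCc1cc(OCc2ccccc2)cc(OC)c1C(=O)Oc1c(OCc2ccccc2)cc(CCC)c(C(=O)O)c1OCc1ccccc1 | intermediate
16 | 2,4-dihydroxy-3-[(4-hydroxy-2-methoxy-6-propylbenzoyl)oxy]-6-propylbenzoic acid | CCCc1cc(O)cc(OC)c1C(=O)Oc1c(O)cc(CCC)c(C(=O)O)c1O | target

**Step count**
Total: 10 steps. Longest linear sequence: 8 steps (1 → 2 → 3 → 4 → 5 → 8 → 9 → 10).

**Steps most likely to fail, with fallbacks**

Step 1 is the riskiest. The aliphatic N–H hydrazone can form the azine, the aryl bromide can be hydrodebrominated, and a nickel–alkyl species can undergo β-hydride loss. The fallback sets out from 1 and 2 and comes back at 4. Propanal 2 is condensed with tert-butylhydrazine to propanal N-tert-butylhydrazone F1, an established acyl-anion equivalent. Pd-catalysed C-arylation of it with 1 (Pd2(dba)3, DPEphos, NaOtBu, toluene, 80 °C) gives 1-[3,5-bis(benzyloxy)phenyl]propan-1-one N-tert-butylhydrazone F2. Aqueous HCl in THF releases 1-[3,5-bis(benzyloxy)phenyl]propan-1-one F3. Huang-Minlon Wolff–Kishner reduction (N2H4·H2O, KOH, diethylene glycol, 130→195 °C) through 1-[3,5-bis(benzyloxy)phenyl]propan-1-one hydrazone F4 then gives 4.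

Step 7 may stall because the free, flanked phenol consumes Vilsmeier reagent at oxygen. The fallback sets out from 11 and comes back at 12. The phenol is acetylated (Ac2O, pyridine) to 2,6-bis(benzyloxy)-4-propylphenyl acetate F5. Rieche formylation (Cl2CHOMe, SnCl4, CH2Cl2, −20 °C) gives 2,6-bis(benzyloxy)-3-formyl-4-propylphenyl acetate F6. Methanolysis (K2CO3, MeOH, rt) gives 12.

Step 8 joins a 2,6-disubstituted acyl chloride to a phenol flanked by two benzyloxy groups, so addition–elimination may be too slow. The fallback sets out from 8 (with 12) and comes back at 14. It replaces acyl transfer by acylium capture: trifluoroacetic anhydride in toluene at rt converts 8 into 4-(benzyloxy)-2-methoxy-6-propylbenzoic trifluoroacetic anhydride F7. This ionises to the linear, alkoxy-stabilised acylium ion, which phenol 12 traps to give 14.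

**Further compounds**
F1 | step 1 | propanal N-tert-butylhydrazone | CCC=NNC(C)(C)C
F2 | step 1 | 1-[3,5-bis(benzyloxy)phenyl]propan-1-one N-tert-butylhydrazone | CCC(=NNC(C)(C)C)c1cc(OCc2ccccc2)cc(OCc2ccccc2)c1
F3 | step 1 | 1-[3,5-bis(benzyloxy)phenyl]propan-1-one | CCC(=O)c1cc(OCc2ccccc2)cc(OCc2ccccc2)c1
F4 | step 1 | 1-[3,5-bis(benzyloxy)phenyl]propan-1-one hydrazone | CCC(=NN)c1cc(OCc2ccccc2)cc(OCc2ccccc2)c1
F5 | step 7 | 2,6-bis(benzyloxy)-4-propylphenyl acetate | CC(=O)Oc1c(OCc2ccccc2)cc(CCC)cc1OCc1ccccc1
F6 | step 7 | 2,6-bis(benzyloxy)-3-formyl-4-propylphenyl acetate | CC(=O)Oc1c(OCc2ccccc2)cc(CCC)c(C=O)c1OCc1ccccc1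
F7 | step 8 | 4-(benzyloxy)-2-methoxy-6-propylbenzoic trifluoroacetic anhydride | CCCc1cc(OCc2ccccc2)cc(OC)c1C(=O)OC(=O)C(F)(F)F
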